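**Plan**

- Retrosynthesis: the three O–CH3 bonds are cut last. In the chlorinated chromone the C4–C4a bond (acylation of 2-chlororesorcinol by an arylacetic acid) and the O1–C2/C2–C3 bonds (one carbon from DMF) are cut next.
- In the genistein half, C4–C4a and O1–C2 are cut together, which leads back to an aryl β-methoxyacrylate. This is cut at the ester C–O bond, and the diaryl ether C–O bond is cut last.
- Enabling feature: in ring A of the genistein half, O1 lies between C8 (which carries the aryloxy group) and C8a, whose other neighbour C4a is the only unsubstituted ortho carbon. An acyl group parked on O1 can therefore shift only to C4a, and O1 then closes onto C2. This fixes the 8-aryloxy pattern and excludes the 6-aryloxy isomer.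
- Forward: the ring A phenol is made by Dakin-type oxidation, the diaryl ether is joined, ring C of the genistein half is closed in the key step, ring C of the 8-chlorochromone is closed next, and all methyl ethers are removed at the end.
- Stereochemistry: the target has no stereocentre. The only stereo-element on the way is the E alkene of the β-methoxyacrylate, set by enolate O-methylation and erased on ring closure.

Key step: step 8

Remark: starting materials 1, 5, 8 and 16 are taken to be catalogue compounds. The E geometry drawn for 10–13 is the expected thermodynamic one and has no bearing on the product.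

**Route**

Step 1
Reactants: 1 2-hydroxy-4,6-dimethoxybenzaldehyde
Product: 2 2-(benzyloxy)-4,6-dimethoxybenzaldehyde
Conditions: BnBr, K2CO3, DMF, 60 °C
Reagents that add atoms: benzyl bromide, BrCc1ccccc1
Why: Williamson etherification of the acidic, chelated ortho-hydroxyl; benzyl is chosen because it survives peracid and copper coupling and falls to hydrogenolysis without touching methyl ethers.

Step 2
Reactants: 2 2-(benzyloxy)-4,6-dimethoxybenzaldehyde
Product: 4 2-(benzyloxy)-4,6-dimethoxyphenol, via aryl formate 3 (not isolated)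
Conditions: mCPBA, CH2Cl2, 0 °C to rt; aq. NaHCO3 wash; then K2CO3 (cat.), MeOH, rt, argon
Reagents that add atoms: mCPBA, O=C(OO)c1cccc(Cl)c1
Why: Dakin-type Baeyer–Villiger oxidation, in which the electron-rich trialkoxyaryl group migrates in preference to hydrogen, followed by methanolysis of the formate; the phenol is oxidation-prone and should be used promptly.

Step 3
Reactants: 4 2-(benzyloxy)-4,6-dimethoxyphenol; 5 methyl 2-(4-iodophenyl)acetate
Product: 6 methyl 2-{4-[2-(benzyloxy)-4,6-dimethoxyphenoxy]phenyl}acetate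
Conditions: CuI (10 mol%), picolinic acid (20 mol%), K3PO4 (anhydrous), DMSO, 90 °C, argon
Reagents that add atoms: none
Why: Ullmann-type C–O coupling catalysed by monovalent copper; the picolinic acid system is established for phenols with two ortho substituents, and the mild phosphate base leaves the methyl arylacetate intact.

Step 4
Reactants: 6 methyl 2-{4-[2-(benzyloxy)-4,6-dimethoxyphenoxy]phenyl}acetate
Product: 7 methyl 2-[4-(2-hydroxy-4,6-dimethoxyphenoxy)phenyl]acetate
Conditions: H2 (1 atm), Pd/C (10%), EtOAc–MeOH, rt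
Reagents that add atoms: none
Why: Hydrogenolysis of the benzyl ether; diaryl ether, methyl ethers and ester are inert under these conditions.

Step 5
Reactants: 8 methyl 2-(4-methoxyphenyl)acetate
Product: 10 methyl (E)-3-methoxy-2-(4-methoxyphenyl)prop-2-enoate, via sodium enolate 9 (not isolated)
Conditions: NaH, HCO2Me, THF, 0 °C to rt; then Me2SO4, DMF, rt
Reagents that add atoms: methyl formate, COC=O; dimethyl sulfate, COS(=O)(=O)OC
Why: Crossed Claisen formylation of the arylacetate followed by O-methylation of the formyl-ester enolate, the standard entry to β-methoxyacrylates; the E isomer (methoxy anti to the ester) is the expected thermodynamic product.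

Step 6
Reactants: 10 methyl (E)-3-methoxy-2-(4-methoxyphenyl)prop-2-enoate
Product: 11 (E)-3-methoxy-2-(4-methoxyphenyl)prop-2-enoic acid
Conditions: LiOH·H2O, THF–MeOH–H2O, 50 °C; then 1 M HCl, 0 °C
Reagents that add atoms: lithium hydroxide, [Li+].[OH-]
Why: Saponification of the methyl ester; the vinylogous carbonate is a poor Michael acceptor toward hydroxide, so the enol ether should persist, and cold acidification avoids its hydrolysis.

Step 7
Reactants: 7 methyl 2-[4-(2-hydroxy-4,6-dimethoxyphenoxy)phenyl]acetate; 11 (E)-3-methoxy-2-(4-methoxyphenyl)prop-2-enoic acid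
Product: 12 2-[4-(2-methoxy-2-oxoethyl)phenoxy]-3,5-dimethoxyphenyl (E)-3-methoxy-2-(4-methoxyphenyl)prop-2-enoate
Conditions: EDC·HCl, DMAP, CH2Cl2, 0 °C to rt
Reagents that add atoms: none
Why: Steglich esterification of the only free phenol; the acid has no α-hydrogen, so ketene formation is excluded and DMAP acyl transfer should overcome the single ortho substituent.

Step 8
Reactants: 12 2-[4-(2-methoxy-2-oxoethyl)phenoxy]-3,5-dimethoxyphenyl (E)-3-methoxy-2-(4-methoxyphenyl)prop-2-enoate
Product: 14 methyl 2-[4-({5,7-dimethoxy-3-(4-methoxyphenyl)-4-oxo-4H-chromen-8-yl}oxy)phenyl]acetate, via ortho-hydroxy ketone 13 (not isolated)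
Conditions: TiCl4 (3 equiv), ClCH2CH2Cl, 0 °C to 40 °C; then aq. HCl, 0 °C
Reagents that add atoms: none
Why: Proposed new method: TiCl4 binds the ester carbonyl, the acyl–oxygen bond ionises to a titanium phenoxide and a β-methoxy-stabilised (vinylogous) acylium ion, and recombination at the only free ortho carbon forms C4–C4a as the chelated ortho-hydroxy ketone 13; the same oxygen then adds to the β-carbon of the enone in a 6-endo-trig oxa-Michael closure and methanol is expelled, which forms O1–C2 and makes ring C aromatic. The closest known reaction type is the Lewis-acid Fries rearrangement of aryl acrylates with in situ oxa-Michael closure to chroman-4-ones, combined with the familiar addition–elimination closure of ortho-hydroxyaryl β-amino- or β-alkoxy-enones to chromones. No stereocentre is formed, and the alkene geometry of 12 is lost when C2 passes through its sp3 stage. The selectivity needed is acylation at C4a and not at the para carbon C6: titanium chelation delivers the acyl group ortho, C6 is shielded by two flanking methoxy groups, and a C6 ketone cannot cyclise, so reversible acylation of this electron-rich ring should drain toward the irreversible chromone closure. The methyl arylacetate, the diaryl ether and the aryl methyl ethers are expected to be spectators at or below 40 °C.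

Step 9
Reactants: 14 methyl 2-[4-({5,7-dimethoxy-3-(4-methoxyphenyl)-4-oxo-4H-chromen-8-yl}oxy)phenyl]acetate
Product: 15 2-[4-({5,7-dimethoxy-3-(4-methoxyphenyl)-4-oxo-4H-chromen-8-yl}oxy)phenyl]acetic acid
Conditions: 3 M HCl, 1,4-dioxane, 90 °C
Reagents that add atoms: water, O
Why: Acid-catalysed ester hydrolysis is chosen because hydroxide can open the chromone at C2, whereas chromones, diaryl ethers and aryl methyl ethers tolerate hot aqueous acid.

Step 10
Reactants: 15 2-[4-({5,7-dimethoxy-3-(4-methoxyphenyl)-4-oxo-4H-chromen-8-yl}oxy)phenyl]acetic acid; 16 2-chlororesorcinol (2-chlorobenzene-1,3-diol, 3 equiv)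
Product: 18 8-[4-(8-chloro-7-hydroxy-4-oxo-4H-chromen-3-yl)phenoxy]-5,7-dimethoxy-3-(4-methoxyphenyl)-4H-chromen-4-one, via deoxybenzoin 17 (not isolated)
Conditions: BF3·Et2O, 85 °C; then DMF, MsCl, 60 °C
Reagents that add atoms: N,N-dimethylformamide, CN(C)C=O
Why: BF3-mediated Friedel–Crafts acylation of the resorcinol (its two reactive carbons are equivalent by symmetry, so only the 3-chloro-2,4-dihydroxyphenyl ketone can form), followed by formylation of the boron-chelated enol with the DMF/MsCl Vilsmeier-type reagent and cyclisation with loss of dimethylamine, the established one-pot synthesis of 7-hydroxyisoflavones.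

Step 11
Reactants: 18 8-[4-(8-chloro-7-hydroxy-4-oxo-4H-chromen-3-yl)phenoxy]-5,7-dimethoxy-3-(4-methoxyphenyl)-4H-chromen-4-one
Product: 19 Bisoflavolin H, 8-[4-(8-chloro-7-hydroxy-4-oxo-4H-chromen-3-yl)phenoxy]-5,7-dihydroxy-3-(4-hydroxyphenyl)-4H-chromen-4-one
Conditions: BBr3 (10 equiv), CH2Cl2, −78 °C to rt; then H2O, 0 °C
Reagents that add atoms: none
Why: Lewis-acid cleavage of the three aryl methyl ethers (the C5 ether assisted by the neighbouring carbonyl); diaryl ethers, the aryl chloride and the chromone rings are not cleaved by BBr3.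

**Compound list**

1 | 2-hydroxy-4,6-dimethoxybenzaldehyde | O=Cc1c(O)cc(OC)cc1OC | starting material
2 | 2-(benzyloxy)-4,6-dimethoxybenzaldehyde | O=Cc1c(OCc2ccccc2)cc(OC)cc1OC | intermediate
3 | 2-(benzyloxy)-4,6-dimethoxyphenyl formate | O=COc1c(OCc2ccccc2)cc(OC)cc1OC | intermediate (not isolated)
4 | 2-(benzyloxy)-4,6-dimethoxyphenol | Oc1c(OCc2ccccc2)cc(OC)cc1OC | intermediate
5 | methyl 2-(4-iodophenyl)acetate | COC(=O)Cc1ccc(I)cc1 | starting material
6 | methyl 2-{4-[2-(benzyloxy)-4,6-dimethoxyphenoxy]phenyl}acetate | COC(=O)Cc1ccc(Oc2c(OCc3ccccc3)cc(OC)cc2OC)cc1 | intermediate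
7 | methyl 2-[4-(2-hydroxy-4,6-dimethoxyphenoxy)phenyl]acetate | COC(=O)Cc1ccc(Oc2c(O)cc(OC)cc2OC)cc1 | intermediate
8 | methyl 2-(4-methoxyphenyl)acetate | COC(=O)Cc1ccc(OC)cc1 | starting material
9 | sodium enolate of methyl 2-(4-methoxyphenyl)-3-oxopropanoate (enolate geometry not fixed) | [Na+].[O-]C=C(C(=O)OC)c1ccc(OC)cc1 | intermediate (not isolated)
10 | methyl (E)-3-methoxy-2-(4-methoxyphenyl)prop-2-enoate | CO/C=C(/C(=O)OC)c1ccc(OC)cc1 | intermediate
11 | (E)-3-methoxy-2-(4-methoxyphenyl)prop-2-enoic acid | CO/C=C(/C(=O)O)c1ccc(OC)cc1 | intermediate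
12 | 2-[4-(2-methoxy-2-oxoethyl)phenoxy]-3,5-dimethoxyphenyl (E)-3-methoxy-2-(4-methoxyphenyl)prop-2-enoate | CO/C=C(/C(=O)Oc1cc(OC)cc(OC)c1Oc1ccc(CC(=O)OC)cc1)c1ccc(OC)cc1 | intermediate (key-step precursor)
13 | methyl 2-[4-(2-hydroxy-4,6-dimethoxy-3-{(E)-3-methoxy-2-(4-methoxyphenyl)prop-2-enoyl}phenoxy)phenyl]acetate | CO/C=C(/C(=O)c1c(O)c(Oc2ccc(CC(=O)OC)cc2)c(OC)cc1OC)c1ccc(OC)cc1 | intermediate (not isolated)
14 | methyl 2-[4-({5,7-dimethoxy-3-(4-methoxyphenyl)-4-oxo-4H-chromen-8-yl}oxy)phenyl]acetate | COC(=O)Cc1ccc(Oc2c(OC)cc(OC)c3c(=O)c(-c4ccc(OC)cc4)coc23)cc1 | intermediate (key-step product)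
15 | 2-[4-({5,7-dimethoxy-3-(4-methoxyphenyl)-4-oxo-4H-chromen-8-yl}oxy)phenyl]acetic acid | OC(=O)Cc1ccc(Oc2c(OC)cc(OC)c3c(=O)c(-c4ccc(OC)cc4)coc23)cc1 | intermediate
16 | 2-chlororesorcinol (2-chlorobenzene-1,3-diol) | Oc1cccc(O)c1Cl | starting material
17 | 1-(3-chloro-2,4-dihydroxyphenyl)-2-[4-({5,7-dimethoxy-3-(4-methoxyphenyl)-4-oxo-4H-chromen-8-yl}oxy)phenyl]ethan-1-one | O=C(Cc1ccc(Oc2c(OC)cc(OC)c3c(=O)c(-c4ccc(OC)cc4)coc23)cc1)c1ccc(O)c(Cl)c1O | intermediate (not isolated)
18 | 8-[4-(8-chloro-7-hydroxy-4-oxo-4H-chromen-3-yl)phenoxy]-5,7-dimethoxy-3-(4-methoxyphenyl)-4H-chromen-4-one | O=c1c(-c2ccc(Oc3c(OC)cc(OC)c4c(=O)c(-c5ccc(OC)cc5)coc34)cc2)coc2c(Cl)c(O)ccc12 | intermediate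
19 | Bisoflavolin H | O=c1c(-c2ccc(Oc3c(O)cc(O)c4c(=O)c(-c5ccc(O)cc5)coc34)cc2)coc2c(Cl)c(O)ccc12 | target

**Step count**

Total: 11 steps. Longest linear sequence: 9 steps (steps 1, 2, 3, 4, 7, 8, 9, 10, 11); steps 5 and 6 prepare the acid partner in parallel.

**Steps most likely to fail**

1. Step 8. The ester may ionise without productive recombination and simply return phenol 7. The acyl group may also settle at the carbon between the two methoxy groups, or titanium may strip the enol-ether methyl group (or the C5 methyl ether) before the cascade is complete. Loss of the C5 methyl group alone would be harmless, since step 11 removes it anyway. Fallback with known chemistry, from 7 back to 14: phenol 7 would be O-acylated with 4-methoxyphenylacetyl chloride (Et3N, DMAP, CH2Cl2) to 2-[4-(2-methoxy-2-oxoethyl)phenoxy]-3,5-dimethoxyphenyl 2-(4-methoxyphenyl)acetate F1. A classical Fries rearrangement of this aryl arylacetate (BF3·Et2O, 80 °C) would move the acyl group to the same ortho carbon and give the ortho-hydroxy deoxybenzoin, methyl 2-[4-(2-hydroxy-4,6-dimethoxy-3-[2-(4-methoxyphenyl)acetyl]phenoxy)phenyl]acetate F2. The established BF3·Et2O/DMF/MsCl one-carbon closure would then deliver 14. The ester relay on the same oxygen is kept, but acyl shift and ring closure become two separate known operations.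

2. Step 3. Copper-mediated C–O bond formation may be slow for a phenoxide flanked by two alkoxy groups. The electron-rich phenol may also be oxidised, or the methyl ester partly saponified, in hot basic DMSO. Fallback, from 4 back to 6: SNAr of 4 on 4-fluoroacetophenone (K2CO3, DMF, 120 °C, argon) would give 1-{4-[2-(benzyloxy)-4,6-dimethoxyphenoxy]phenyl}ethan-1-one F3. Willgerodt–Kindler reaction (S8, morpholine, 130 °C) would convert it to 2-{4-[2-(benzyloxy)-4,6-dimethoxyphenoxy]phenyl}-1-(morpholin-4-yl)ethane-1-thione F4. Hydrolysis (KOH, EtOH–H2O, reflux) would give 2-{4-[2-(benzyloxy)-4,6-dimethoxyphenoxy]phenyl}acetic acid F5, and Fischer esterification (MeOH, cat. H2SO4) would return 6.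

3. Step 10. Direct C-acylation may stall on the chlorine-deactivated resorcinol. The activated acid could instead attack the electron-rich C6–H of ring A in a second molecule, and the Vilsmeier-type reagent could formylate at an unintended site. Fallback, from 15 and 16 back to 18: Steglich esterification of 15 with excess 16 (EDC·HCl, DMAP, CH2Cl2) would give the mono-ester, 2-chloro-3-hydroxyphenyl 2-[4-({5,7-dimethoxy-3-(4-methoxyphenyl)-4-oxo-4H-chromen-8-yl}oxy)phenyl]acetate F6. A Fries rearrangement (TiCl4, CH2Cl2, or BF3·Et2O, 80 °C) would convert it to ketone 17, which would now be isolated; ortho and para migration lead to the same ketone by symmetry. A separate BF3·Et2O/DMF/MsCl closure on purified 17 would then give 18.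

**Further compounds**

F1 | step 8 | 2-[4-(2-methoxy-2-oxoethyl)phenoxy]-3,5-dimethoxyphenyl 2-(4-methoxyphenyl)acetate | COC(=O)Cc1ccc(Oc2c(OC(=O)Cc3ccc(OC)cc3)cc(OC)cc2OC)cc1
F2 | step 8 | methyl 2-[4-(2-hydroxy-4,6-dimethoxy-3-[2-(4-methoxyphenyl)acetyl]phenoxy)phenyl]acetate | COC(=O)Cc1ccc(Oc2c(O)c(C(=O)Cc3ccc(OC)cc3)c(OC)cc2OC)cc1
F3 | step 3 | 1-{4-[2-(benzyloxy)-4,6-dimethoxyphenoxy]phenyl}ethan-1-one | CC(=O)c1ccc(Oc2c(OCc3ccccc3)cc(OC)cc2OC)cc1
F4 | step 3 | 2-{4-[2-(benzyloxy)-4,6-dimethoxyphenoxy]phenyl}-1-(morpholin-4-yl)ethane-1-thione | S=C(Cc1ccc(Oc2c(OCc3ccccc3)cc(OC)cc2OC)cc1)N1CCOCC1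
F5 | step 3 | 2-{4-[2-(benzyloxy)-4,6-dimethoxyphenoxy]phenyl}acetic acid | OC(=O)Cc1ccc(Oc2c(OCc3ccccc3)cc(OC)cc2OC)cc1
F6 | step 10 | 2-chloro-3-hydroxyphenyl 2-[4-({5,7-dimethoxy-3-(4-methoxyphenyl)-4-oxo-4H-chromen-8-yl}oxy)phenyl]acetate | O=C(Cc1ccc(Oc2c(OC)cc(OC)c3c(=O)c(-c4ccc(OC)cc4)coc23)cc1)Oc1cccc(O)c1Cl
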